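The ring bond between C-4 (the carbonyl carbon next to the chain-bearing C-3) and C-5 (the hydroxylated carbon) of the 2,5-dihydroxy-1,4-benzoquinone ring joins two oxygen-bearing, acyl-type carbons of like polarity, and the route rests on disconnecting it. The key step, a thermal Moore rearrangement, forges it by diradical coupling. A squarate-derived 4-(ethoxyethynyl)-4-hydroxycyclobutenone opens to an enynylketene whose ketene carbon bonds to the ethoxy-bearing alkyne carbon, expanding the four-membered ring to the fully substituted quinone in one operation. Ring atoms C-1 to C-4 thus come from squaric acid, C-5 and C-6 from an ynol ether. The (E)-nonadec-14-enyl chain arrives as an organolithium, and hydrolysis of the two alkyl ethers ends the route.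

Key step: step 5

Assumption: 13-bromotridecan-1-ol and (E)-hex-1-en-1-ylboronic acid are taken as purchasable; compounds 7 and 11 are racemic, and their single stereocentre is destroyed in the operation that follows.

Step 1
Reactants: 1 13-bromotridecan-1-ol; 2 (E)-hex-1-en-1-ylboronic acid
Product: 3 (E)-nonadec-14-en-1-ol
Conditions: Pd(OAc)2 (5 mol%), P(t-Bu)2Me (10 mol%), KOt-Bu (3 equiv), t-amyl alcohol, rt
Reagents that add atoms: none
Why: Suzuki–Miyaura coupling of an unactivated primary alkyl bromide with an alkenylboronic acid: the bulky, electron-rich trialkylphosphine should let zerovalent palladium insert into the C–Br bond at room temperature faster than β-hydride elimination can follow, the hexenyl group is transferred with retention of its (E) geometry, and the free hydroxyl should be tolerated in the alcohol solvent.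

Step 2
Reactants: 3 (E)-nonadec-14-en-1-ol
Product: 4 (E)-19-iodononadec-5-ene [(E)-nonadec-14-en-1-yl iodide]
Conditions: I2, PPh3, imidazole, CH2Cl2, 0 °C to rt
Reagents that add atoms: iodine, II
Why: Appel-type (Garegg–Samuelsson) iodination: iodide displaces the alkoxyphosphonium ion of the primary alcohol in an SN2 step, and the isolated (E)-alkene should be untouched because the iodine is taken up by the phosphine before the alcohol is added.

Step 3
Reactants: 4 (E)-19-iodononadec-5-ene; 5 dimethyl squarate
Product: 8 3-methoxy-4-[(E)-nonadec-14-en-1-yl]cyclobut-3-ene-1,2-dione, via alkyllithium 6 (not isolated), via hydroxycyclobutenone adduct 7 (not isolated)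
Conditions: t-BuLi (2.1 equiv), Et2O/pentane, −78 °C; add to 5, THF, −78 °C; aq. NH4Cl; crude, conc. HCl (cat.), CH2Cl2, rt
Reagents that add atoms: none
Why: Lithium–iodine exchange with two equivalents of t-BuLi should give the primary alkyllithium cleanly, its 1,2-addition to one carbonyl of the squarate ester stops at the mono-adduct at −78 °C, and acid-catalysed allylic transposition of the carbinol with loss of methanol (the standard squarate to 3-alkyl-4-alkoxycyclobutenedione sequence) gives 8.

Step 4
Reactants: 8 3-methoxy-4-[(E)-nonadec-14-en-1-yl]cyclobut-3-ene-1,2-dione; 9 ethoxyacetylene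
Product: 11 4-(ethoxyethynyl)-4-hydroxy-3-methoxy-2-[(E)-nonadec-14-en-1-yl]cyclobut-2-en-1-one, via lithium ethoxyacetylide 10 (not isolated)
Conditions: 9, n-BuLi, THF, −78 °C; then 8, −78 °C; aq. NH4Cl at −78 °C
Reagents that add atoms: none
Why: 1,2-Addition of a lithium acetylide to a cyclobutenedione: the carbonyl next to the chain-bearing carbon is a vinylogous ester and is deactivated, so the acetylide should attack the carbonyl next to the methoxy-bearing carbon, which places the carbinol between the ynol ether and the methoxy group; the new quaternary stereocentre forms as a racemate and is destroyed in step 5.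

Step 5
Reactants: 11 4-(ethoxyethynyl)-4-hydroxy-3-methoxy-2-[(E)-nonadec-14-en-1-yl]cyclobut-2-en-1-one
Product: 14 5-ethoxy-2-methoxy-3-[(E)-nonadec-14-en-1-yl]cyclohexa-2,5-diene-1,4-dione, via enynylketene 12 (not isolated), via aryl-phenoxyl diradical 13 (not isolated)
Conditions: toluene (0.01 M), argon, 110 °C
Reagents that add atoms: none
Why: Heating should trigger conrotatory 4π-electrocyclic opening of the cyclobutenone C1–C4 bond, the donor hydroxyl rotating outward so that enynylketene 12 holds the ynol ether cis to the ketene; the ketene carbon then bonds to the ethoxy-bearing alkyne terminus to give the aromatic aryl-phenoxyl diradical 13, and transfer of the hydroxyl hydrogen to the aryl radical centre delivers quinone 14. The closest known reaction type is the Moore rearrangement of 4-alkynyl-4-hydroxycyclobutenones to 1,4-benzoquinones, the enyne-ketene counterpart of the Myers–Saito cyclization. The six-membered ring closes in a 6-endo-dig sense at the distal alkyne carbon, joining two carbons that are both acyl-type electrophiles in polar terms, hence the diradical pathway. No stereocentre is formed and the carbinol centre of 11 is destroyed. The step needs six- over five-membered closure (the 5-exo mode would give an alkylidenecyclopentenedione), which should be secured because the alkoxy group does not stabilise an exocyclic vinyl radical whereas distal closure gains aromaticity; the placement of chain, methoxy and ethoxy groups is already fixed by the regiochemistry of step 4. Working at about 110 °C in dilute solution should keep the ethyl ynol ether below the temperature of its retro-ene loss of ethylene, and the remote (E)-alkene is a spectator.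

Step 6
Reactants: 14 5-ethoxy-2-methoxy-3-[(E)-nonadec-14-en-1-yl]cyclohexa-2,5-diene-1,4-dione
Product: 15 2,5-dihydroxy-3-[(E)-nonadec-14-en-1-yl]cyclohexa-2,5-diene-1,4-dione
Conditions: 2 M aq. NaOH, EtOH/THF, rt to 50 °C; then 2 M HCl
Reagents that add atoms: sodium hydroxide, [Na+].[OH-]
Why: Vinylogous ester saponification: hydroxide adds to C-2 and C-5 of the quinone and expels methoxide and ethoxide (addition–elimination), driven by formation of the resonance-stabilised dianion of the dihydroxyquinone, which acidification converts into the target; the isolated alkene should not react.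

Compound list
1 | 13-bromotridecan-1-ol | OCCCCCCCCCCCCCBr | starting material
2 | (E)-hex-1-en-1-ylboronic acid | CCCC/C=C/B(O)O | starting material
3 | (E)-nonadec-14-en-1-ol | CCCC/C=C/CCCCCCCCCCCCCO | intermediate
4 | (E)-19-iodononadec-5-ene | CCCC/C=C/CCCCCCCCCCCCCI | intermediate
5 | dimethyl squarate (3,4-dimethoxycyclobut-3-ene-1,2-dione) | COC1=C(OC)C(=O)C1=O | starting material
6 | (E)-nonadec-14-en-1-yllithium | [Li]CCCCCCCCCCCCC/C=C/CCCC | intermediate (not isolated)
7 | 4-hydroxy-2,3-dimethoxy-4-[(E)-nonadec-14-en-1-yl]cyclobut-2-en-1-one (racemic) | COC1=C(OC)C(O)(CCCCCCCCCCCCC/C=C/CCCC)C1=O | intermediate (not isolated)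
8 | 3-methoxy-4-[(E)-nonadec-14-en-1-yl]cyclobut-3-ene-1,2-dione | COC1=C(CCCCCCCCCCCCC/C=C/CCCC)C(=O)C1=O | intermediate
9 | ethoxyacetylene (ethoxyethyne) | CCOC#C | starting material
10 | lithium ethoxyacetylide | CCOC#C[Li] | intermediate (not isolated)
11 | 4-(ethoxyethynyl)-4-hydroxy-3-methoxy-2-[(E)-nonadec-14-en-1-yl]cyclobut-2-en-1-one (racemic) | CCOC#CC1(O)C(OC)=C(CCCCCCCCCCCCC/C=C/CCCC)C1=O | intermediate
12 | (3Z)-6-ethoxy-4-hydroxy-3-methoxy-2-[(E)-nonadec-14-en-1-yl]hexa-1,3-dien-5-yn-1-one (enynylketene) | CCCC/C=C/CCCCCCCCCCCCCC(=C=O)/C(OC)=C(/O)C#COCC | intermediate (not isolated)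
13 | 2-ethoxy-4-hydroxy-5-methoxy-6-[(E)-nonadec-14-en-1-yl]phenoxyl-3-yl diradical | CCOc1[c]c(O)c(OC)c(CCCCCCCCCCCCC/C=C/CCCC)c1[O] | intermediate (not isolated)
14 | 5-ethoxy-2-methoxy-3-[(E)-nonadec-14-en-1-yl]cyclohexa-2,5-diene-1,4-dione | CCOC1=CC(=O)C(OC)=C(CCCCCCCCCCCCC/C=C/CCCC)C1=O | intermediate
15 | 2,5-dihydroxy-3-[(E)-nonadec-14-en-1-yl]cyclohexa-2,5-diene-1,4-dione | CCCC/C=C/CCCCCCCCCCCCCC1=C(O)C(=O)C=C(O)C1=O | target

Total steps: 6. Longest linear sequence: 6 steps (from 1).

Steps most likely to fail

Step 5 (key step). The diradical closure may take the five-membered course at the proximal alkyne carbon, or the ethyl ynol ether may lose ethylene by a retro-ene process before the cyclobutenone opens. The fallback sets out from 8 and forms the same C-4–C-5 bond by a pericyclic closure that has no regiochemical alternative. (Z)-2-Ethoxyethenyllithium F1, generated from (Z)-1-bromo-2-ethoxyethene and t-BuLi in THF at −78 °C, should add to the same carbonyl of 8 to give 4-[(Z)-2-ethoxyethenyl]-4-hydroxy-3-methoxy-2-[(E)-nonadec-14-en-1-yl]cyclobut-2-en-1-one F2. Thermolysis of F2 in toluene should open the ring and close the resulting dienylketene by 6π-electrocyclisation, and tautomerisation would give 5-ethoxy-2-methoxy-3-[(E)-nonadec-14-en-1-yl]benzene-1,4-diol F3. Oxidation with Ag2O in Et2O should convert F3 into 14, where the fallback comes back to the route.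

Step 4. The acid-labile ynol ether carbinol may hydrate or decompose during quench and chromatography, or the acetylide may add sluggishly. The fallback sets out from 8 and postpones the C-5 oxygen. HC≡CMgBr (ethynylmagnesium bromide) in THF at −78 °C should give 4-ethynyl-4-hydroxy-3-methoxy-2-[(E)-nonadec-14-en-1-yl]cyclobut-2-en-1-one F4. Moore rearrangement of F4 in p-xylene at 138 °C should close the same ring bond and give 2-methoxy-3-[(E)-nonadec-14-en-1-yl]cyclohexa-2,5-diene-1,4-dione F5. Conjugate addition of methanol promoted by ZnCl2, with reoxidation by air, should go to C-5 because the C-4 carbonyl is deactivated as a vinylogous ester, giving 2,5-dimethoxy-3-[(E)-nonadec-14-en-1-yl]cyclohexa-2,5-diene-1,4-dione F6. Hydrolysis of F6 with aqueous NaOH and acidification, as in step 6, comes back to the route at 15.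

Step 1. The alkylpalladium intermediate may undergo β-hydride elimination, the free alkoxide may form ethers with the bromide, or the boronic acid may protodeboronate. The fallback sets out from 1 and builds the alkene by alkyne alkylation and trans reduction. Hex-1-yn-1-yllithium F7, from 1-hexyne and n-BuLi (2.2 equiv) in THF/DMPU, should be alkylated by 1 to give nonadec-14-yn-1-ol F8. Dissolving-metal reduction of F8 with Na in NH3/THF at −33 °C should give the (E)-alkene and comes back to the route at 3.

Further compounds
F1 | step 5 | (Z)-2-ethoxyethenyllithium | CCO/C=C\[Li]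
F2 | step 5 | 4-[(Z)-2-ethoxyethenyl]-4-hydroxy-3-methoxy-2-[(E)-nonadec-14-en-1-yl]cyclobut-2-en-1-one (racemic) | CCO/C=C\C1(O)C(OC)=C(CCCCCCCCCCCCC/C=C/CCCC)C1=O
F3 | step 5 | 5-ethoxy-2-methoxy-3-[(E)-nonadec-14-en-1-yl]benzene-1,4-diol | CCOc1cc(O)c(OC)c(CCCCCCCCCCCCC/C=C/CCCC)c1O
F4 | step 4 | 4-ethynyl-4-hydroxy-3-methoxy-2-[(E)-nonadec-14-en-1-yl]cyclobut-2-en-1-one (racemic) | C#CC1(O)C(OC)=C(CCCCCCCCCCCCC/C=C/CCCC)C1=O
F5 | step 4 | 2-methoxy-3-[(E)-nonadec-14-en-1-yl]cyclohexa-2,5-diene-1,4-dione | COC1=C(CCCCCCCCCCCCC/C=C/CCCC)C(=O)C=CC1=O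
F6 | step 4 | 2,5-dimethoxy-3-[(E)-nonadec-14-en-1-yl]cyclohexa-2,5-diene-1,4-dione | COC1=CC(=O)C(OC)=C(CCCCCCCCCCCCC/C=C/CCCC)C1=O
F7 | step 1 | hex-1-yn-1-yllithium | CCCCC#C[Li]
F8 | step 1 | nonadec-14-yn-1-ol | CCCCC#CCCCCCCCCCCCCCO
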